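**Strategy.** The aryl–C7 bond is made one oxidation level above the target: the benzylidene carbon C7 is β to ring carbon C5 and γ to O1, so it is the terminus of a propargyl ether O1–C5H2–C4≡C7. A Sonogashira coupling joins guaiacyl iodide 7 to the complete, enantiopure epoxy propargyl ether 5 (ring A, C2, latent C3–CH2OH) in one operation; its precursor contains neither the tetrahydrofuran ring nor an olefin. The following titanocene(III) epoxide-opening/5-exo-dig radical cyclisation closes C3–C4, sets C3 trans to C2 and, because hydrogen is delivered last to the aryl-bearing vinyl radical from the open C5 side, the E-olefin. Mitsunobu esterification and desilylation finish.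

Key step: step 6

Remark: locants used throughout are O1, C2 (bears ring A), C3 (bears the CH2O arm), C4 (exocyclic C4=C7) and C5 of the tetrahydrofuran; ring B is the aryl group on C7, ring C the benzoate.

**Step 1**
Reactants: 1 vanillin
Product: 2 3-methoxy-4-[(triisopropylsilyl)oxy]benzaldehyde
Conditions: TIPSCl, imidazole, DMF, rt
Reagents that add atoms: triisopropylsilyl chloride, CC(C)[Si](Cl)(C(C)C)C(C)C
Why: Imidazole-promoted O-silylation masks the phenol for the organometallic and alkoxide steps, and an aryl TIPS ether is chosen because it should survive Grignard reagents, NaH and amine bases.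

**Step 2**
Reactants: 2 3-methoxy-4-[(triisopropylsilyl)oxy]benzaldehyde
Product: 3 rac-1-{3-methoxy-4-[(triisopropylsilyl)oxy]phenyl}prop-2-en-1-ol
Conditions: vinylmagnesium bromide, THF, −78 → 0 °C; then H2O
Reagents that add atoms: vinylmagnesium bromide, C=C[Mg]Br
Why: Grignard 1,2-addition to the aryl aldehyde gives the racemic secondary allylic alcohol that carries the future C2.

**Step 3**
Reactants: 3 rac-1-{3-methoxy-4-[(triisopropylsilyl)oxy]phenyl}prop-2-en-1-ol
Product: 4 (S)-{3-methoxy-4-[(triisopropylsilyl)oxy]phenyl}[(2R)-oxiran-2-yl]methanol (erythro)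
Conditions: Ti(OiPr)4 (cat.), L-(+)-DIPT (cat.), t-BuOOH (less than 0.5 equiv), 4 Å MS, CH2Cl2, −20 °C
Reagents that add atoms: tert-butyl hydroperoxide, CC(C)(C)OO
Why: In this Sharpless kinetic resolution (Katsuki–Sharpless epoxidation) the (R)-enantiomer of a 1-aryl allylic alcohol is epoxidised much faster and erythro-selectively with L-(+)-DIPT, so stopping below half conversion should give 4 with the C2 configuration of the target under catalyst control, while the slow (S)-alcohol is separated and the oxirane centre is erased later.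

**Step 4**
Reactants: 4 (S)-{3-methoxy-4-[(triisopropylsilyl)oxy]phenyl}[(2R)-oxiran-2-yl]methanol
Product: 5 (2R)-2-[(S)-{3-methoxy-4-[(triisopropylsilyl)oxy]phenyl}(prop-2-yn-1-yloxy)methyl]oxirane
Conditions: NaH, propargyl bromide, Bu4NI (cat.), THF, −20 → 0 °C
Reagents that add atoms: propargyl bromide, C#CCBr
Why: Williamson etherification of the sodium alkoxide with the reactive propargylic bromide at low temperature should outrun Payne rearrangement, as in routine benzylations of such epoxy alcohols, and touches no stereocentre.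

**Step 5**
Reactants: 6 4-iodo-2-methoxyphenol
Product: 7 (4-iodo-2-methoxyphenoxy)triisopropylsilane
Conditions: TIPSCl, imidazole, DMF, rt
Reagents that add atoms: triisopropylsilyl chloride, CC(C)[Si](Cl)(C(C)C)C(C)C
Why: The same O-silylation as in step 1 keeps ring B free of an acidic, H-donating phenol during the coupling, the radical step and the esterification.

**Step 6**
Reactants: 5 (2R)-2-[(S)-{3-methoxy-4-[(triisopropylsilyl)oxy]phenyl}(prop-2-yn-1-yloxy)methyl]oxirane, 7 (4-iodo-2-methoxyphenoxy)triisopropylsilane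
Product: 8 (2R)-2-[(S)-{3-methoxy-4-[(triisopropylsilyl)oxy]phenyl}({3-[3-methoxy-4-(triisopropylsilyloxy)phenyl]prop-2-yn-1-yl}oxy)methyl]oxirane
Conditions: PdCl2(PPh3)2 (cat.), CuI (cat.), Et3N/THF, degassed, rt → 40 °C
Reagents that add atoms: none
Why: Sonogashira coupling, in which oxidative addition of Pd(0) into the C–I bond of 7, transmetalation with the copper acetylide of 5 and reductive elimination form the aryl–C7 bond as a C(sp2)–C(sp) bond; the closest known reaction type is the Pd/Cu coupling of aryl iodides with propargyl ethers. No ring is closed and no stereocentre is created, so C2 and the oxirane are carried through unchanged. The step exploits that C7 is β to C5 and γ to O1, which lets the bond be made at the alkyne level where no olefin geometry exists. The selectivity needed is chemoselectivity for the terminal alkyne C–H over the oxirane and the benzylic propargylic C–O bond, and it is secured by the mild amine base near room temperature and the inertness of both groups to Pd(0)/Cu(I); oxygen is excluded to suppress Glaser dimerisation. Placing the aryl group on the alkyne before ring closure is what makes hydrogen, not the aryl group, the last substituent delivered to C7 in step 7.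

**Step 7**
Reactants: 8 (2R)-2-[(S)-{3-methoxy-4-[(triisopropylsilyl)oxy]phenyl}({3-[3-methoxy-4-(triisopropylsilyloxy)phenyl]prop-2-yn-1-yl}oxy)methyl]oxirane
Product: 9 [(2R,3S,4E)-4-{3-methoxy-4-[(triisopropylsilyl)oxy]benzylidene}-2-{3-methoxy-4-[(triisopropylsilyl)oxy]phenyl}tetrahydrofuran-3-yl]methanol
Conditions: Cp2TiCl2, Zn dust, THF, rt; then 1 M HCl
Reagents that add atoms: none
Why: Titanocene(III) (Nugent–RajanBabu) homolytic epoxide opening gives the more substituted C3 radical, which closes 5-exo-dig onto the aryl alkyne through a chair-like transition state with the C2 aryl group pseudo-equatorial, setting C3 trans to C2 under substrate control; the linear aryl-stabilised vinyl radical is then quenched by hydrogen (solvent or Cp2TiCl/H+) from the less hindered C5 side, which should place ring B cis to C3 (E).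

**Step 8**
Reactants: 9 [(2R,3S,4E)-4-{3-methoxy-4-[(triisopropylsilyl)oxy]benzylidene}-2-{3-methoxy-4-[(triisopropylsilyl)oxy]phenyl}tetrahydrofuran-3-yl]methanol, 10 4-hydroxybenzoic acid
Product: 11 [(2R,3S,4E)-4-{3-methoxy-4-[(triisopropylsilyl)oxy]benzylidene}-2-{3-methoxy-4-[(triisopropylsilyl)oxy]phenyl}tetrahydrofuran-3-yl]methyl 4-hydroxybenzoate
Conditions: PPh3, DIAD, THF, 0 °C → rt
Reagents that add atoms: none
Why: In this Mitsunobu esterification the carboxylic acid is far more acidic than the phenol of 10 and is the pronucleophile engaged, so the primary alcohol should be acylated chemoselectively at CH2 without a protecting group on ring C and without touching a stereocentre.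

**Step 9**
Reactants: 11 [(2R,3S,4E)-4-{3-methoxy-4-[(triisopropylsilyl)oxy]benzylidene}-2-{3-methoxy-4-[(triisopropylsilyl)oxy]phenyl}tetrahydrofuran-3-yl]methyl 4-hydroxybenzoate
Product: 12 agastenol, [(2R,3S,4E)-4-(4-hydroxy-3-methoxybenzylidene)-2-(4-hydroxy-3-methoxyphenyl)tetrahydrofuran-3-yl]methyl 4-hydroxybenzoate
Conditions: TBAF, AcOH, THF, 0 °C
Reagents that add atoms: none
Why: Fluoride cleaves both aryl Si–O bonds, and acetic acid buffering keeps the liberated phenols protonated so that neither quinone-methide opening of the C2–O1 benzylic ether nor attack on the benzoate should occur.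

**Compound list**
1 | vanillin (4-hydroxy-3-methoxybenzaldehyde) | COc1cc(C=O)ccc1O | starting material
2 | 3-methoxy-4-[(triisopropylsilyl)oxy]benzaldehyde | COc1cc(C=O)ccc1O[Si](C(C)C)(C(C)C)C(C)C | intermediate
3 | rac-1-{3-methoxy-4-[(triisopropylsilyl)oxy]phenyl}prop-2-en-1-ol | C=CC(O)c1ccc(O[Si](C(C)C)(C(C)C)C(C)C)c(OC)c1 | intermediate
4 | (S)-{3-methoxy-4-[(triisopropylsilyl)oxy]phenyl}[(2R)-oxiran-2-yl]methanol | O[C@@H](c1ccc(O[Si](C(C)C)(C(C)C)C(C)C)c(OC)c1)[C@H]1CO1 | intermediate
5 | (2R)-2-[(S)-{3-methoxy-4-[(triisopropylsilyl)oxy]phenyl}(prop-2-yn-1-yloxy)methyl]oxirane | C#CCO[C@@H](c1ccc(O[Si](C(C)C)(C(C)C)C(C)C)c(OC)c1)[C@H]1CO1 | intermediate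
6 | 4-iodo-2-methoxyphenol | COc1cc(I)ccc1O | starting material
7 | (4-iodo-2-methoxyphenoxy)triisopropylsilane | COc1cc(I)ccc1O[Si](C(C)C)(C(C)C)C(C)C | intermediate
8 | (2R)-2-[(S)-{3-methoxy-4-[(triisopropylsilyl)oxy]phenyl}({3-[3-methoxy-4-(triisopropylsilyloxy)phenyl]prop-2-yn-1-yl}oxy)methyl]oxirane | COc1cc(C#CCO[C@@H](c2ccc(O[Si](C(C)C)(C(C)C)C(C)C)c(OC)c2)[C@H]2CO2)ccc1O[Si](C(C)C)(C(C)C)C(C)C | intermediate
9 | [(2R,3S,4E)-4-{3-methoxy-4-[(triisopropylsilyl)oxy]benzylidene}-2-{3-methoxy-4-[(triisopropylsilyl)oxy]phenyl}tetrahydrofuran-3-yl]methanol | COc1cc(/C=C2/CO[C@@H](c3ccc(O[Si](C(C)C)(C(C)C)C(C)C)c(OC)c3)[C@@H]2CO)ccc1O[Si](C(C)C)(C(C)C)C(C)C | intermediate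
10 | 4-hydroxybenzoic acid | OC(=O)c1ccc(O)cc1 | starting material
11 | [(2R,3S,4E)-4-{3-methoxy-4-[(triisopropylsilyl)oxy]benzylidene}-2-{3-methoxy-4-[(triisopropylsilyl)oxy]phenyl}tetrahydrofuran-3-yl]methyl 4-hydroxybenzoate | COc1cc(/C=C2/CO[C@@H](c3ccc(O[Si](C(C)C)(C(C)C)C(C)C)c(OC)c3)[C@@H]2COC(=O)c2ccc(O)cc2)ccc1O[Si](C(C)C)(C(C)C)C(C)C | intermediate
12 | agastenol | COc1cc(/C=C2/CO[C@@H](c3ccc(O)c(OC)c3)[C@@H]2COC(=O)c2ccc(O)cc2)ccc1O | target

**Total steps:** 9. **Longest linear sequence:** 8 (steps 1–4 and 6–9).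

**Steps most likely to fail**

Step 7. The hydrogen transfer that ends the radical cascade may show poor side selectivity at C7 (E/Z mixture), and ring closure may be incompletely trans-selective. Fallback, setting out from 8: the cyclisation is run unchanged, the (2R,3S,4Z) alcohol F1 is separated and converted to 9 by triplet-sensitised E/Z photoisomerisation (thioxanthone or fac-Ir(ppy)3, visible light, MeCN). This replaces kinetic control by photostationary control: the E isomer, whose aryl ring is twisted out of conjugation by the C3 substituent, should be the poorer energy acceptor and accumulate. The route is rejoined at 9.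

Step 4. The epoxy alkoxide may undergo Payne rearrangement before alkylation, or take the silyl group from the phenol. Fallback, setting out from 3: the resolution is run in the opposite sense (D-(−)-DIPT, slightly more than half an equivalent of t-BuOOH), so that the unwanted enantiomer is consumed as the epoxy alcohol ent-4 F2 and the (R)-allylic alcohol F3 is recovered. F3 is propargylated (NaH, propargyl bromide, with no oxirane present) to the enyne F4, whose allyl double bond is epoxidised with mCPBA to give 5 together with its oxirane epimer F5. The pair is carried on, F5 giving the epimeric coupling product F6 in step 6, because both oxirane configurations lead to the same C3 radical in step 7. The route is rejoined at 5.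

Step 8. The free phenol of 10 may compete as a nucleophile (O-alkylation, oligo-ester formation) under Mitsunobu activation. Fallback, setting out from 9: Steglich esterification with commercial 4-acetoxybenzoic acid (EDC·HCl, DMAP, CH2Cl2) gives the acetate-protected ester F7, whose aryl acetate is cleaved selectively by aminolysis with pyrrolidine (CH2Cl2, 0 °C). The route is rejoined at 11.

**Further compounds**
F1 | step 7 | [(2R,3S,4Z)-4-{3-methoxy-4-[(triisopropylsilyl)oxy]benzylidene}-2-{3-methoxy-4-[(triisopropylsilyl)oxy]phenyl}tetrahydrofuran-3-yl]methanol | COc1cc(/C=C2\CO[C@@H](c3ccc(O[Si](C(C)C)(C(C)C)C(C)C)c(OC)c3)[C@@H]2CO)ccc1O[Si](C(C)C)(C(C)C)C(C)C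
F2 | step 4 | ent-4, (R)-{3-methoxy-4-[(triisopropylsilyl)oxy]phenyl}[(2S)-oxiran-2-yl]methanol | O[C@H](c1ccc(O[Si](C(C)C)(C(C)C)C(C)C)c(OC)c1)[C@@H]1CO1
F3 | step 4 | (R)-1-{3-methoxy-4-[(triisopropylsilyl)oxy]phenyl}prop-2-en-1-ol | O[C@@H](c1ccc(O[Si](C(C)C)(C(C)C)C(C)C)c(OC)c1)C=C
F4 | step 4 | triisopropyl{2-methoxy-4-[(1R)-1-(prop-2-yn-1-yloxy)prop-2-en-1-yl]phenoxy}silane | C#CCO[C@@H](c1ccc(O[Si](C(C)C)(C(C)C)C(C)C)c(OC)c1)C=C
F5 | step 4 | (2S)-2-[(S)-{3-methoxy-4-[(triisopropylsilyl)oxy]phenyl}(prop-2-yn-1-yloxy)methyl]oxirane | C#CCO[C@@H](c1ccc(O[Si](C(C)C)(C(C)C)C(C)C)c(OC)c1)[C@@H]1CO1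
F6 | step 4 | (2S)-2-[(S)-{3-methoxy-4-[(triisopropylsilyl)oxy]phenyl}({3-[3-methoxy-4-(triisopropylsilyloxy)phenyl]prop-2-yn-1-yl}oxy)methyl]oxirane | COc1cc(C#CCO[C@@H](c2ccc(O[Si](C(C)C)(C(C)C)C(C)C)c(OC)c2)[C@@H]2CO2)ccc1O[Si](C(C)C)(C(C)C)C(C)C
F7 | step 8 | [(2R,3S,4E)-4-{3-methoxy-4-[(triisopropylsilyl)oxy]benzylidene}-2-{3-methoxy-4-[(triisopropylsilyl)oxy]phenyl}tetrahydrofuran-3-yl]methyl 4-acetoxybenzoate | COc1cc(/C=C2/CO[C@@H](c3ccc(O[Si](C(C)C)(C(C)C)C(C)C)c(OC)c3)[C@@H]2COC(=O)c2ccc(OC(C)=O)cc2)ccc1O[Si](C(C)C)(C(C)C)C(C)C
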